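**Route in one sentence:** the imidazole is not condensed or cross-coupled but made from another azole, a 1-sulfonyl-4-(indol-3-yl)-1,2,3-triazole, which loses N2 over a rhodium catalyst and takes up the C≡N unit of an indole-3-carbonitrile as N3–C2.

**Assumptions:** 6-bromo-1H-indole-3-carboxaldehyde, p-toluenesulfonyl azide and dimethyl (1-diazo-2-oxopropyl)phosphonate are taken as purchasable. The 1H/3H tautomers of the imidazole interconvert, so "2,4-" and "2,5-disubstituted" describe the same compound.

## Structural features

Nortopsentin A (C19H12Br2N4) is an achiral, fully aromatic tris-heteroaryl. A central 1H-imidazole carries a 6-bromo-1H-indol-3-yl group at C2 and a second, identical one at C4, each through an indole C3–imidazole carbon bond, and C5 carries only hydrogen. There is no stereocentre, so the constitutional demands are the 2,4(5) placement of the indoles and bromine at C6 of each indole. The fragile groups are the two aryl C–Br bonds (oxidative addition to zerovalent palladium, halogen–metal exchange, hydrogenolysis), the two electron-rich NH-indoles (acids, oxidants, electrophiles) and three acidic N–H bonds. The real difficulty is the central ring: it must be formed between two indole C3 positions while both C–Br bonds stay intact. Condensation chemistry is handicapped because the indole nitrogen lone pair makes C3 acyl and cyano groups poor electrophiles (vinylogous amide and cyanamide). The key step exploits two features. First, N3=C2(indolyl) of the imidazole is a nitrile in disguise. Second, N1–C5H=C4(indolyl) is N1, C5 and C4 of a 1-sulfonyl-4-(indolyl)-1,2,3-triazole that has expelled its N2–N3 unit as dinitrogen. Because both indolyl groups are identical, both halves derive from one aldehyde, whose formyl carbon becomes imidazole C2 in one half and C4 in the other.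

## Logic of the disconnections

**9 ⇒ 8.** The three N–S bonds (imidazole N1, both indole N1) are cut. All three N–H groups are carried as 4-methylbenzenesulfonamides so that the indole π systems are switched off during carbene chemistry. The demand is one solvolytic operation that cleaves three sulfonamides and leaves both C–Br bonds alone.

**8 ⇒ 6 + 4 (key).** Imidazole N3–C4 and N1–C2 are cut. C2≡N3 is kept as the nitrile of 4; N1, C5 and C4 are kept as N1, C5 and C4 of the triazole in 6, whose N2 and N3 leave as N2. This settles the central ring and both inter-ring attachments in one convergent, neutral step and reduces the target to two copies of the same indole with a one-carbon or two-carbon C3 substituent. The demand is that the catalyst-bound carbene from 6 is captured by the nitrile nitrogen of 4 and by nothing else.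

**6 ⇒ 5 + tosyl azide.** Triazole N1–C5 and N3–C4 are cut, the two bonds of an azide–alkyne cycloaddition. Copper catalysis gives only the 1,4-isomer, which places the sulfonylated nitrogen next to C5–H as the key step requires. The demand is that the cuprated triazole is protonated before it can open to a ketenimine.

**5 ⇒ 2.** The terminal alkyne carbon is cut off: one-carbon homologation of the formyl group with a diazophosphonate. The formyl carbon of 2 becomes imidazole C4 and the added carbon becomes C5. The demand is that the N–S bond of 2 survives basic methanol long enough.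

**4 ⇒ 2.** The nitrile nitrogen is cut off: the formyl group of 2 is taken to C≡N through its oxime with hydroxylamine. The formyl carbon of 2 becomes imidazole C2.

**2 ⇒ 1.** The indole N–S bond is cut; 1 carries the bromine at C6 and the C3 carbon from the start, so no regiochemical question about bromine ever arises.

## Other disconnections considered

**Alternative 1:** (first to mind) Cut the two inter-ring C–C bonds, indole C3–imidazole C2 and indole C3–imidazole C4. The forward key steps are two Suzuki–Miyaura couplings of 2,4-diiodo-1-{[2-(trimethylsilyl)ethoxy]methyl}-1H-imidazole A1 with [6-bromo-1-(tert-butyldimethylsilyl)-1H-indol-3-yl]boronic acid A2 over a zerovalent palladium catalyst such as Pd(PPh3)4. The chosen plan is preferred for three reasons. The catalyst would have to distinguish the imidazole C–I bonds from the aryl C–Br bonds, and A2 carries a boronic acid and an aryl bromide in one molecule, so self-coupling is open. Indol-3-ylboronic acids protodeboronate easily. Making A2 needs a selective metalation at C3 beside the C6 bromide, and two couplings plus two kinds of deprotection make the route longer.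

**Alternative 2:** Cut imidazole N1–C5 and N3–C4, closure at the heteroatoms. The forward key step is condensation of 6-bromo-1H-indole-3-carboximidamide A3 with 2-bromo-1-(6-bromo-1H-indol-3-yl)ethan-1-one A4. This is workable and no longer than the chosen plan, but it is the conventional construction. Both electrophilic carbons it relies on are deactivated by the indole nitrogen lone pair, so formation of A3 from its nitrile and the final cyclodehydration are sluggish, while A4 can self-alkylate. The chosen step reverses the polarity: the nitrile acts as a nucleophile through nitrogen and the indolyl group acts as the donor of a donor/acceptor carbene, so the same electronic feature helps.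

**Alternative 3:** Keep the imidazole and cut both indole pyrrole rings at C3–C3a and N1–C2: a two-directional double Fischer indolisation of 2,2'-(1H-imidazole-2,4-diyl)diacetaldehyde A5 with (3-bromophenyl)hydrazine A6. The [3,3] shift of a meta-substituted aryl hydrazone can engage either ortho carbon, so each indole can close as the 4-bromo or the 6-bromo isomer, and two closures give a family of regioisomers. A5 is a doubly enolisable heteroaryl acetaldehyde, and the basic imidazole buffers the acid promoter. In the chosen plan the bromine position is bought with 1.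

Key step: step 5

## Steps

Step 1
Reactants: 1 6-bromo-1H-indole-3-carboxaldehyde
Product: 2 6-bromo-1-(4-methylbenzenesulfonyl)-1H-indole-3-carboxaldehyde
Conditions: NaH, THF, 0 °C; then TsCl, 0 °C → rt
Reagents that add atoms: p-toluenesulfonyl chloride, Cc1ccc(cc1)S(Cl)(=O)=O
Why: N-sulfonylation of the sodium salt of an acidic 3-acylindole N–H; the sulfonyl group removes the vinylogous amide character of the aldehyde and deactivates the indole π system for step 5.

Step 2
Reactants: 2 6-bromo-1-(4-methylbenzenesulfonyl)-1H-indole-3-carboxaldehyde
Product: 4 6-bromo-1-(4-methylbenzenesulfonyl)-1H-indole-3-carbonitrile, via aldoxime 3 (not isolated)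
Conditions: NH2OH·HCl, HCO2Na, HCO2H, 100 °C
Reagents that add atoms: hydroxylamine hydrochloride, Cl.NO
Why: One-pot aldehyde-to-nitrile conversion: oxime formation, then dehydration of the O-formylated aldoxime 3 in hot formic acid; N-sulfonyl indoles and aryl bromides are stable to hot carboxylic acids.

Step 3
Reactants: 2 6-bromo-1-(4-methylbenzenesulfonyl)-1H-indole-3-carboxaldehyde
Product: 5 6-bromo-3-ethynyl-1-(4-methylbenzenesulfonyl)-1H-indole
Conditions: dimethyl (1-diazo-2-oxopropyl)phosphonate, K2CO3, MeOH/THF, 0 °C → rt
Reagents that add atoms: dimethyl (1-diazo-2-oxopropyl)phosphonate, COP(=O)(OC)C(=[N+]=[N-])C(C)=O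
Why: Seyferth–Gilbert homologation in the Ohira–Bestmann variant: methanolysis of the reagent frees the diazomethylphosphonate anion, which adds to the aldehyde in Horner–Wadsworth–Emmons fashion; loss of dimethyl phosphate and N2 with a 1,2-hydrogen shift should give the terminal alkyne. Low temperature and a short reaction time limit methanolysis of the N–S bond.

Step 4
Reactants: 5 6-bromo-3-ethynyl-1-(4-methylbenzenesulfonyl)-1H-indole
Product: 6 6-bromo-1-(4-methylbenzenesulfonyl)-3-[1-(4-methylbenzenesulfonyl)-1H-1,2,3-triazol-4-yl]-1H-indole
Conditions: TsN3, Cu(O2CC4H3S) (copper thiophene-2-carboxylate, 10 mol %), toluene, rt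
Reagents that add atoms: p-toluenesulfonyl azide, Cc1ccc(cc1)S(=O)(=O)N=[N+]=[N-]
Why: Copper-catalysed azide–alkyne cycloaddition with a sulfonyl azide; the monovalent copper carboxylate in a non-basic, non-polar solvent lets the 5-cuprated triazole be protonated before it can open to a ketenimine, and copper catalysis gives only the 1,4-isomer.

Step 5
Reactants: 6 6-bromo-1-(4-methylbenzenesulfonyl)-3-[1-(4-methylbenzenesulfonyl)-1H-1,2,3-triazol-4-yl]-1H-indole; 4 6-bromo-1-(4-methylbenzenesulfonyl)-1H-indole-3-carbonitrile
Product: 8 2,4-bis[6-bromo-1-(4-methylbenzenesulfonyl)-1H-indol-3-yl]-1-(4-methylbenzenesulfonyl)-1H-imidazole, via diazo imine 7 (not isolated)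
Conditions: Rh2(O2CC7H15)4 (2 mol %), 4 (3 equiv), 4 Å MS, ClCH2CH2Cl, 80 °C
Reagents that add atoms: none
Why: The closest known reaction type is the denitrogenative transannulation of 1-sulfonyl-1,2,3-triazoles with nitriles under divalent rhodium carboxylate catalysis, applied here to an indol-3-yl triazole and an indole-3-carbonitrile. Triazole 6 is in ring–chain equilibrium with diazo imine 7 (cleavage of N1–N2), and Rh2(O2CC7H15)4 converts 7 irreversibly into a catalyst-bound azavinyl carbene with loss of N2. The lone pair of the nitrile nitrogen of 4 adds to the electrophilic carbene carbon (new N3–C4 bond) and gives a catalyst-bound nitrilium ylide. The sulfonyl imine nitrogen, whose lone pair is held cis to the carbene carbon by the E geometry of 7, then closes onto the nitrilium carbon (new N1–C2 bond; 5-endo-dig, or equally a 6π 1,5-electrocyclisation of the conjugated nitrile ylide) and the catalyst is released as the ring aromatises. Regiochemistry is fixed by connectivity: the carbene carbon with its indolyl group can only become C4, the nitrile carbon C2 and the imine CH C5, with the sulfonyl group on N1; no stereocentre is formed. The selectivity needed is capture of the carbene by the nitrile and not by an indole C2=C3 bond, a C–Br bond, water or a second carbene. It is secured by the sulfonyl groups and C3 substituents that switch off both indole π systems, by the excess of 4, by the inertness of aryl bromides to rhodium carbenes and by dry conditions. The carbene has no adjacent sp3 C–H bond, so 1,2-hydride shift cannot compete.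

Step 6
Reactants: 8 2,4-bis[6-bromo-1-(4-methylbenzenesulfonyl)-1H-indol-3-yl]-1-(4-methylbenzenesulfonyl)-1H-imidazole
Product: 9 nortopsentin A, 2,4-bis(6-bromo-1H-indol-3-yl)-1H-imidazole
Conditions: KOH, 1,4-dioxane/H2O, 90 °C; then HCl (aq) to pH 7
Reagents that add atoms: none
Why: Sulfonamide solvolysis by hydroxide attack at sulfur: the N-sulfonyl imidazole is an activated sulfonyl azolide, and the two indole sulfonamides follow because the indolide leaving groups are stabilised by the attached imidazole; hydroxide without alkoxide avoids an alkylating sulfonate ester, and aryl bromides are inert to aqueous hydroxide at this temperature.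

## Compound list

1 | 6-bromo-1H-indole-3-carboxaldehyde | O=Cc1c[nH]c2cc(Br)ccc12 | starting material
2 | 6-bromo-1-(4-methylbenzenesulfonyl)-1H-indole-3-carboxaldehyde | O=Cc1cn(S(=O)(=O)c2ccc(C)cc2)c2cc(Br)ccc12 | intermediate
3 | (E)-6-bromo-1-(4-methylbenzenesulfonyl)-1H-indole-3-carboxaldehyde oxime (formed in step 2, not isolated) | O/N=C/c1cn(S(=O)(=O)c2ccc(C)cc2)c2cc(Br)ccc12 | intermediate
4 | 6-bromo-1-(4-methylbenzenesulfonyl)-1H-indole-3-carbonitrile | N#Cc1cn(S(=O)(=O)c2ccc(C)cc2)c2cc(Br)ccc12 | intermediate
5 | 6-bromo-3-ethynyl-1-(4-methylbenzenesulfonyl)-1H-indole | C#Cc1cn(S(=O)(=O)c2ccc(C)cc2)c2cc(Br)ccc12 | intermediate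
6 | 6-bromo-1-(4-methylbenzenesulfonyl)-3-[1-(4-methylbenzenesulfonyl)-1H-1,2,3-triazol-4-yl]-1H-indole | Cc1ccc(cc1)S(=O)(=O)n1cc(nn1)-c1cn(S(=O)(=O)c2ccc(C)cc2)c2cc(Br)ccc12 | intermediate
7 | N-[(1E)-2-[6-bromo-1-(4-methylbenzenesulfonyl)-1H-indol-3-yl]-2-diazoethylidene]-4-methylbenzenesulfonamide (formed in step 5, not isolated) | Cc1ccc(cc1)S(=O)(=O)/N=C/C(=[N+]=[N-])c1cn(S(=O)(=O)c2ccc(C)cc2)c2cc(Br)ccc12 | intermediate
8 | 2,4-bis[6-bromo-1-(4-methylbenzenesulfonyl)-1H-indol-3-yl]-1-(4-methylbenzenesulfonyl)-1H-imidazole | Cc1ccc(cc1)S(=O)(=O)n1cc(nc1-c1cn(S(=O)(=O)c2ccc(C)cc2)c2cc(Br)ccc12)-c1cn(S(=O)(=O)c2ccc(C)cc2)c2cc(Br)ccc12 | intermediate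
9 | nortopsentin A, 2,4-bis(6-bromo-1H-indol-3-yl)-1H-imidazole | Brc1ccc2c(-c3c[nH]c(-c4c[nH]c5cc(Br)ccc45)n3)c[nH]c2c1 | target

## Step count and risk

Total step count: 6. Longest linear sequence: 5 steps (1 → 2 → 5 → 6 → 8 → 9; steps 1, 3, 4, 5, 6). The nitrile branch (step 2) leaves the main line at 2.

**Step 5 (key step).** The most likely failure is slow capture of the catalyst-bound carbene by a nitrile whose nitrogen is only weakly nucleophilic because of the sulfonylated indole. O–H insertion of adventitious water, carbene dimerisation or attack on a sulfonylated indole π bond would then take over, and prolonged heating would erode 6 by loss of its triazole sulfonyl group.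
Fallback (sets out from 5 and 4, comes back at 9): the ring is closed at the heteroatoms instead. Hydration of 5 with the monovalent gold catalyst (Ph3P)AuNTf2 in 1,4-dioxane/H2O at 60 °C should give the methyl ketone 1-[6-bromo-1-(4-methylbenzenesulfonyl)-1H-indol-3-yl]ethan-1-one F1. Its α-bromination with PhNMe3Br3 in THF at rt should give the bromo ketone 2-bromo-1-[6-bromo-1-(4-methylbenzenesulfonyl)-1H-indol-3-yl]ethan-1-one F2. Nitrile 4 is raised with MeAl(Cl)NH2 (from AlMe3 and NH4Cl, toluene, 80 °C) to the amidine 6-bromo-1-(4-methylbenzenesulfonyl)-1H-indole-3-carboximidamide F3. Condensation of F2 with F3 (KHCO3, THF/H2O, reflux) should give the imidazole 2,4-bis[6-bromo-1-(4-methylbenzenesulfonyl)-1H-indol-3-yl]-1H-imidazole F4, and the conditions of step 6 then remove the two remaining sulfonyl groups to give 9.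

**Step 3.** The most likely failure is loss of the protecting group: methanolysis of the N–S bond of the electron-poor 3-formylindole sulfonamide may compete with the homologation, and the resulting indolide aldehyde no longer accepts the phosphonate anion.
Fallback (sets out from 2, comes back at 5): the alkyne is made by olefination and elimination without an alcohol solvent. Wittig chloromethylenation of 2 with (chloromethyl)triphenylphosphonium chloride and NaN(SiMe3)2 in THF (−78 °C → rt) should give the chloroalkene 6-bromo-3-[(Z)-2-chloroethenyl]-1-(4-methylbenzenesulfonyl)-1H-indole F5, expected together with its E isomer. LiN(iPr)2 in THF at −78 °C then removes HCl from both isomers, by anti elimination or by α-elimination and Fritsch–Buttenberg–Wiechell shift, and gives 5 after protonation.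

**Step 4.** The most likely failure is ring opening of the 5-cuprated sulfonyl triazole to an N-sulfonyl ketenimine, which water traps before protonation can occur; hydrolytic loss of the triazole sulfonyl group during isolation is a second risk.
Fallback (sets out from 5, comes back at 6): the triazole is built without a sulfonyl group and sulfonylated afterwards. Cycloaddition of 5 with Me3SiN3 over CuI (monovalent copper) in DMF/MeOH at 100 °C should give the NH-triazole 6-bromo-1-(4-methylbenzenesulfonyl)-3-(1H-1,2,3-triazol-4-yl)-1H-indole F6. Sulfonylation with TsCl and Et3N in CH2Cl2 at 0 °C is expected to fall kinetically on the nitrogen next to C5–H and give 6. Any N2-sulfonyl isomer would have to be separated, since only the N1 isomer can open to 7.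

## Further compounds

F1 | step 5 | 1-[6-bromo-1-(4-methylbenzenesulfonyl)-1H-indol-3-yl]ethan-1-one | CC(=O)c1cn(S(=O)(=O)c2ccc(C)cc2)c2cc(Br)ccc12
F2 | step 5 | 2-bromo-1-[6-bromo-1-(4-methylbenzenesulfonyl)-1H-indol-3-yl]ethan-1-one | O=C(CBr)c1cn(S(=O)(=O)c2ccc(C)cc2)c2cc(Br)ccc12
F3 | step 5 | 6-bromo-1-(4-methylbenzenesulfonyl)-1H-indole-3-carboximidamide | N=C(N)c1cn(S(=O)(=O)c2ccc(C)cc2)c2cc(Br)ccc12
F4 | step 5 | 2,4-bis[6-bromo-1-(4-methylbenzenesulfonyl)-1H-indol-3-yl]-1H-imidazole | Cc1ccc(cc1)S(=O)(=O)n1cc(-c2c[nH]c(n2)-c2cn(S(=O)(=O)c3ccc(C)cc3)c3cc(Br)ccc23)c2ccc(Br)cc12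
F5 | step 3 | 6-bromo-3-[(Z)-2-chloroethenyl]-1-(4-methylbenzenesulfonyl)-1H-indole | Cl/C=C\c1cn(S(=O)(=O)c2ccc(C)cc2)c2cc(Br)ccc12
F6 | step 4 | 6-bromo-1-(4-methylbenzenesulfonyl)-3-(1H-1,2,3-triazol-4-yl)-1H-indole | Cc1ccc(cc1)S(=O)(=O)n1cc(-c2c[nH]nn2)c2ccc(Br)cc12
A1 | alternative 1 | 2,4-diiodo-1-{[2-(trimethylsilyl)ethoxy]methyl}-1H-imidazole | C[Si](C)(C)CCOCn1cc(I)nc1I
A2 | alternative 1 | [6-bromo-1-(tert-butyldimethylsilyl)-1H-indol-3-yl]boronic acid | CC(C)(C)[Si](C)(C)n1cc(B(O)O)c2ccc(Br)cc12
A3 | alternative 2 | 6-bromo-1H-indole-3-carboximidamide | N=C(N)c1c[nH]c2cc(Br)ccc12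
A4 | alternative 2 | 2-bromo-1-(6-bromo-1H-indol-3-yl)ethan-1-one | O=C(CBr)c1c[nH]c2cc(Br)ccc12
A5 | alternative 3 | 2,2'-(1H-imidazole-2,4-diyl)diacetaldehyde | O=CCc1c[nH]c(CC=O)n1
A6 | alternative 3 | (3-bromophenyl)hydrazine | NNc1cccc(Br)c1
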